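Friday's flask takes Tuesday's charge to 65 °C instead of 50 °C, and you want to know which of J, L, the dimer and D holds the most of the charge at the end of each.

the same everywhere: J 0.50 M; G 0.150 M; time 5.0 h

| run | temperature |
|---|---|
| Tuesday's | 50 °C |
| Friday's | 65 °C |

    J + G → J.G (k1 = 0.0181 M⁻¹ min⁻¹, Ea1 = 84.0 kJ mol⁻¹)
    J → L (k2 = 0.00178 min⁻¹, Ea2 = 116 kJ mol⁻¹)
    L → D (k3 = 0.00111 min⁻¹, Ea3 = 106 kJ mol⁻¹)
    J + J ⇌ J2 (K4 = 1.8 M⁻¹, k4 = 0.0486 M⁻¹ min⁻¹, Ea4 = 68.0 kJ mol⁻¹, ΔH4 = −25.0 kJ mol⁻¹)
    J ⇌ X (K5 = 1.47, k5 = 0.00293 min⁻¹, Ea5 = 109 kJ mol⁻¹, ΔH5 = −1.00 kJ mol⁻¹)
    (constants at 50 °C)

- percent here means J units held: one J2 counts as two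
- two of one species on the left: rate k times its square, two consumed each time
- the constants hold at 50 °C; other temperatures follow from the activation energies and enthalpies

- which of these there is most of at the end, counted by the J in it, Tuesday's (L / D / J2 / J)
- which of these there is most of at the end, counted by the J in it, Friday's (L / D / J2 / J)
- the largest of these amounts at the end, in percent of the J charged, Tuesday's
- the largest of these amounts at the end, in percent of the J charged, Friday's

Count turnovers. For L going to D on Tuesday, rate constant times hours gives 0.333. This is the turnover count of the step, the number of lifetimes of L that the run contains, and the D made over any stretch is the count of that stretch times the average L over it.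

First question: can D lead on Tuesday? The ring closure from J to L has a count of 0.534, so both steps of the chain stay below one. In a rough reckoning with J held at its full charge and no L lost, L climbs in a straight line and averages half its final value, which puts D near 8.89 % of the charge. J is not held there: the dimer balance with 1.8 M⁻¹, reckoned at the charge with no other partner, leaves about 51.8 % of it free. So I count D out on Tuesday.

Second question: who leads on Tuesday instead? With free J held at that share, L would reach about 27.6 %, and free J is falling while L is fed. My reckoning by hand does not separate J, L and the dimer, so it names no Tuesday leader.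

Third question: what does the heat do? Friday's counts become 3.62 for the ring closure and 1.92 for L going to D, both above one. G, the limiting reagent of its step, can bind 30.0 % of the J charge, which leaves 70.0 % if all of G is used. A plain two-step chain with these counts, reckoned with no J waiting in X or the dimer, carries 71.8 % through to D, so I expect D to lead on Friday at about 50.2 %.

The forecast names J at 24 % for Tuesday and D at 42 % for Friday, with “most of the rest passing through L to D”. My Friday figure stands higher than its figure, and for Tuesday it names a leader where my reckoning names none.

The simulation gives J at 25.1 % on Tuesday, with L at 16.2 %, and D at 39.6 % on Friday.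

In Tuesday's flask, L stood at 10.7 % after 2.50 h and 16.2 % after 5.00 h, which from a start at nothing gives a straight-line average of about 9.41 %, and 0.333 of that is 3.13 % against 3.32 % of D found. Now read Tuesday's flask later, at 8.0 h. The extra stretch has a count of 0.200, and the mean of L at its two ends is 17.9 %, which adds 3.57 % of the charge to the D already there and makes 6.89 %. That later reading shows 6.94 % of D.

(The constants used here were chosen freely; what happens was integrated by code.)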